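## Analysis of the target

The target 31 is a dimeric flavan-3-ol. An upper epigallocatechin unit is bonded through C4 to C8 of a lower epigallocatechin unit, and each unit carries a galloyl ester on O3. Ring B of the upper unit bears at C2' an aryl ether to a meta oxygen of the lower galloyl ring (ring D). This closes a 16-membered ring whose members are upper C2, C3 and C4, lower C8, C8a, O1, C2 and C3, the ester O and C, three carbons of ring D, the ether O, and C2' and C1' of ring B. There are five stereocentres: the lower unit is (2R,3R), and the upper unit is (2R,3R,4R), with ring B cis to O3 and O3 trans to the lower unit on C4. The fifteen free phenols, two of them in pyrogallol rings, are sensitive to air and base, C2 of a free flavan epimerises in base, and the interflavan bond is cleaved by acid. The difficulties are the hindered diaryl ether, the macrocycle, and the stereotriad on upper ring C, whose C4 carries two electron-rich aryl groups and ionises easily. The strategy rests on one feature: upper C2 and C3 are neighbours in both the pyran ring and the macrocycle. Without O1 and O3 they are the two carbons of an alkyne between C1' of ring B and C4, and C2, being benzylic to the oxygen-rich ring B, is the alkyne carbon that should accept the ring-A oxygen in a 6-endo sense.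

## Retrosynthetic reasoning

31 to 30. All fifteen phenols are masked as benzyl ethers in 30, so the last step is one hydrogenolysis and no second type of protecting group has to be removed from the polyphenol.

30 to 28 to 26 and 27. The upper C2–H bond is cut, which leads back to the 2-methoxy ketal 28. The forward step ionises the ketal and delivers hydride to C2. The O3–acyl bond is cut next, giving alcohol 26 and acid 27. The ester is installed before the reduction because its carbonyl can bridge to C2 on the face of O3, leaving the opposite face open to hydride. This is what places ring B cis to O3.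

26 to 24. The C3–O and C2–OMe bonds are removed together, giving the enol ether 24. The forward reaction is an epoxidation in an alcohol solvent. The lower flavan on C4 shields one face, so oxygen should arrive trans to it, and the epoxide is opened at the benzylic acetal carbon C2.

24 to 23 to 22. The O1–C2 bond is cut, which unmasks an alkyne flanked by ring B and by C4, with the ring-A oxygen as a free phenol in 23 and as its methoxymethyl ether in 22. The forward step is a π-acid-catalysed 6-endo addition of the phenol, directed to C2 by ring B.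

22 to 21. The triple bond C2≡C3 is cut by the reverse of alkyne metathesis. This is the only disconnection that opens the macrocycle at two carbons that carry neither stereochemistry nor steric bulk. The diyne 21 has methyl-capped alkynes on ring B and on C4, and the forward step has only to favour ring closure over oligomerisation.

21 to 19 to 13 and 18. The methyl cap is removed (19), then the C4–C8 bond is cut. The forward reaction is a copper-catalysed asymmetric propargylic substitution of the racemic acetate 18 by C8 of the ester 13. It needs a terminal alkyne, which is why the cap is added afterwards. This is the only catalyst-controlled stereocentre of the route.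

13 to 12 and 10, and 12 to 11. The ester on lower O3 is cut to give the pentabenzyl ether 12 of natural 11 and the acid 10. The lower unit therefore comes with both stereocentres from the chiral pool.

10 to 9 to 7 to 6 to 5 and 2. The acid is taken back to its methyl ester 9, the propynyl group to the ethynyl group of 7, and that to the aldehyde of 6. The diaryl ether C2'–O bond is then cut between bromide 5 and phenol 2. The aldehyde has two roles: it activates the ortho bromide for copper-mediated etherification and it is the precursor of the alkyne.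

18 to 16 to 15 to 14, 5 to 4 to 3, and 2 to 1. These are protecting-group and one-carbon operations on three simple oxygenated benzene derivatives. One phenol of 14 is kept apart as the methoxymethyl ether, since it becomes O1.

## Alternatives that were turned down

Alternative 1: Upper ring C is disconnected at C4–C4a. The precursor A1 is an open chain. C4 carries the lower flavan (through C8) and a methyl ether, C3 the galloyl ester, and C2 both ring B (already etherified to ring D) and a 3,5-bis(benzyloxy)phenyl ether that is the future ring A. In the forward step a silyl triflate removes the methoxy group. The ester carbonyl bridges the C4 cation on the face of O3, and the carbon ortho to the ether oxygen attacks from the other face to give the bisflavan A2 with the 3,4-trans relationship.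
- In its favour: C2 and C3 are made as ordinary sp3 centres, and no oxidation is needed after ring closure. Acyl participation is used where it is best understood, at a cation flanked by the ester.
- Against it: C2 of A1 is a benzylic aryl ether on an oxygen-rich ring and can ionise under the same Lewis acid, which threatens loss of the ether or epimerisation. The attacking arene is only a dialkoxyphenyl ether facing a strongly stabilised cation. Three contiguous acyclic stereocentres must be built on a substrate that already holds the lower flavan and the diaryl ether. A2 is still open, so two deprotections and a macrolactonisation onto the hindered axial lower 3-OH remain.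
- Comparison: this alternative is stronger on the C3/C4 relationship. The chosen route offers instead a ring closure at two sp carbons, tolerant of all functionality, a lower unit used as it comes from 11, and a shorter sequence after the key event.

Alternative 2: The lower pyran ring and the macrocycle are disconnected together at C3–C4 and O1–C2 of the lower unit. The precursor A3 is a complete upper unit whose C4 carries a phloroglucinol ring with a free phenol and an ortho hydroxymethyl group, and whose ring D is esterified as a (Z)-2-arylvinyl ester. On heating, A3 loses water across the phenol and the benzylic alcohol, and the resulting heterodiene adds to the tethered enol ester. This gives A4, which is identical with 30.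
- In its favour: it has the best step economy of the four strategies. One step forms two bonds, two rings and both lower stereocentres with the cis relationship fixed by the alkene geometry, and it ends one hydrogenolysis from the target.
- Against it: the absolute configuration of lower C2 and C3 depends only on how the macrocyclic transition state folds, with no element to predict it. The aryl and acyloxy groups polarise the alkene in opposite senses, so the regiochemistry is not secured. The (Z)-enol ester is difficult to make and keep. The natural lower unit 11 goes unused.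
- Comparison: this alternative is stronger in convergence. The chosen route offers instead stereocentres that are each set by an identifiable element (chiral pool, chiral ligand, C4 aryl group, acyl participation) and a ring closure that forms no stereocentre.

Alternative 3: The diaryl ether C2'–O bond is disconnected inside the macrocycle. In the precursor A5, ring B of an otherwise complete, benzylated 4→8 dimer is a brominated ortho-quinone monoketal and ring D has one free phenol. Under a caesium base the phenoxide adds to the bromine-bearing carbon and bromide leaves, giving the macrocyclic aryloxy dienone A6.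
- In its favour: both galloyl esters and the interflavan bond can be assembled by established flavan chemistry. The addition–elimination is a proven way to make crowded galloyl aryl ethers.
- Against it: ring B must be brominated and differentially protected before the flavan is built, because ring A of a flavan brominates first, so the upper unit is also a de novo synthesis here. The dienone is prone to dimerisation and carries the acidic, vinylogous C2–H of the flavan next to it. The ring closure joins two hindered positions across 16 atoms. After it, the ketal must be hydrolysed and the quinone reduced, or a residual methyl ether cleaved, on the fully assembled molecule.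
- Comparison: this alternative is stronger on the stereochemistry of upper ring C, which it never has to create late. The chosen route offers instead a mild, functional-group-tolerant ring closure and an end game with only benzyl ethers to remove.

Key step: step 15

Remark: locants follow flavan numbering. The upper unit is the one substituted at C4, the lower unit the one substituted at C8. Ring D is the galloyl ring on lower O3 that carries the aryl ether.
Remark: compounds 1, 3, 11, 14 and 27 are taken as purchased.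
Assumption: the sense of induction of the pybox ligand in step 13 cannot be predicted for a 2,6-dioxygenated aryl group. The antipode that gives 4R is to be chosen in a first small run, as both antipodes are available.

## Route

Step 1
Reactants: 1 methyl gallate
Product: 2 methyl 3,4-bis(benzyloxy)-5-hydroxybenzoate
Conditions: BnBr (2.0 equiv), K2CO3 (2.0 equiv), DMF, 0 °C to rt; chromatography
Reagents that add atoms: benzyl bromide, BrCc1ccccc1
Why: Williamson etherification; the 4-OH para to the ester is the most acidic and should react first, the second benzyl group then goes to one of the two equivalent meta hydroxyls, so the main dibenzyl ether should be the 3,4-isomer, to be separated from mono- and tribenzyl ethers.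

Step 2
Reactants: 3 3,4,5-trihydroxybenzaldehyde
Product: 4 3,4,5-tris(benzyloxy)benzaldehyde
Conditions: BnBr (3.6 equiv), K2CO3, DMF, 60 °C, N2
Reagents that add atoms: benzyl bromide, BrCc1ccccc1
Why: exhaustive Williamson etherification of the three phenols; the aldehyde has no enolisable position.

Step 3
Reactants: 4 3,4,5-tris(benzyloxy)benzaldehyde
Product: 5 2-bromo-3,4,5-tris(benzyloxy)benzaldehyde
Conditions: NBS (1.05 equiv), MeCN, rt
Reagents that add atoms: N-bromosuccinimide, O=C1CCC(=O)N1Br
Why: electrophilic aromatic bromination; C2 and C6 are equivalent and each is ortho and para to a benzyloxy group, while the phenyl rings of the benzyl ethers are not activated.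

Step 4
Reactants: 5 2-bromo-3,4,5-tris(benzyloxy)benzaldehyde; 2 methyl 3,4-bis(benzyloxy)-5-hydroxybenzoate
Product: 6 methyl 3,4-bis(benzyloxy)-5-[2,3,4-tris(benzyloxy)-6-formylphenoxy]benzoate
Conditions: CuI (20 mol %), picolinic acid (40 mol %), K3PO4, DMSO, 90 °C, Ar
Reagents that add atoms: none
Why: Ullmann-type C–O coupling; the ortho formyl group assists oxidative addition at the hindered bromide, as ortho carbonyl groups do in the classical copper-mediated synthesis of galloyl diaryl ethers, and the aldehyde has no α-hydrogen to lose under base.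

Step 5
Reactants: 6 methyl 3,4-bis(benzyloxy)-5-[2,3,4-tris(benzyloxy)-6-formylphenoxy]benzoate
Product: 7 methyl 3,4-bis(benzyloxy)-5-[2,3,4-tris(benzyloxy)-6-ethynylphenoxy]benzoate
Conditions: dimethyl (1-diazo-2-oxopropyl)phosphonate, K2CO3, MeOH/THF, rt
Reagents that add atoms: dimethyl (1-diazo-2-oxopropyl)phosphonate, CC(=O)C(=[N+]=[N-])P(=O)(OC)OC
Why: Ohira–Bestmann variant of the Seyferth–Gilbert homologation; the conditions are mild enough for the methyl ester, for which methanolysis is degenerate.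

Step 6
Reactants: 7 methyl 3,4-bis(benzyloxy)-5-[2,3,4-tris(benzyloxy)-6-ethynylphenoxy]benzoate
Product: 9 methyl 3,4-bis(benzyloxy)-5-[2,3,4-tris(benzyloxy)-6-(prop-1-ynyl)phenoxy]benzoate, via lithium acetylide 8 (not isolated)
Conditions: LiN(SiMe3)2 (1.1 equiv), THF, −78 °C; MeOTf, −78 to −20 °C
Reagents that add atoms: methyl trifluoromethanesulfonate, COS(=O)(=O)C(F)(F)F
Why: deprotonation of the terminal alkyne by a non-nucleophilic amide and C-methylation of the acetylide; at −78 °C neither the amide nor the acetylide should attack the electron-rich benzoate.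

Step 7
Reactants: 9 methyl 3,4-bis(benzyloxy)-5-[2,3,4-tris(benzyloxy)-6-(prop-1-ynyl)phenoxy]benzoate
Product: 10 3,4-bis(benzyloxy)-5-[2,3,4-tris(benzyloxy)-6-(prop-1-ynyl)phenoxy]benzoic acid
Conditions: LiOH, THF/MeOH/H2O, 40 °C; then aq. HCl
Reagents that add atoms: lithium hydroxide, [Li+].[OH-]
Why: saponification of an unhindered methyl benzoate; ethers and the internal alkyne are inert to hydroxide.

Step 8
Reactants: 11 (−)-epigallocatechin
Product: 12 (2R,3R)-5,7-bis(benzyloxy)-2-[3,4,5-tris(benzyloxy)phenyl]chroman-3-ol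
Conditions: BnBr (5.5 equiv), K2CO3, degassed DMF, 0 °C to rt, Ar
Reagents that add atoms: benzyl bromide, BrCc1ccccc1
Why: Williamson etherification of the five phenols; carbonate does not deprotonate the secondary 3-OH, and low temperature under argon should suppress C2 epimerisation and oxidation of the pyrogallol ring.

Step 9
Reactants: 12 (2R,3R)-5,7-bis(benzyloxy)-2-[3,4,5-tris(benzyloxy)phenyl]chroman-3-ol; 10 3,4-bis(benzyloxy)-5-[2,3,4-tris(benzyloxy)-6-(prop-1-ynyl)phenoxy]benzoic acid
Product: 13 (2R,3R)-5,7-bis(benzyloxy)-2-[3,4,5-tris(benzyloxy)phenyl]chroman-3-yl 3,4-bis(benzyloxy)-5-[2,3,4-tris(benzyloxy)-6-(prop-1-ynyl)phenoxy]benzoate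
Conditions: DCC, DMAP, CH2Cl2, rt
Reagents that add atoms: none
Why: Steglich esterification, the standard way to galloylate the axial 3-OH of benzylated epi-flavans; acid 10 is a gallic acid derivative of the same kind.

Step 10
Reactants: 14 2,4,6-trihydroxybenzaldehyde
Product: 15 2,4-bis(benzyloxy)-6-hydroxybenzaldehyde
Conditions: BnBr (2.1 equiv), K2CO3 (2.1 equiv), DMF, 0 °C to rt; chromatography
Reagents that add atoms: benzyl bromide, BrCc1ccccc1
Why: Williamson etherification; the para hydroxyl reacts first, then one of the two equivalent ortho hydroxyls, and the last one is held back by its hydrogen bond to the aldehyde.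

Step 11
Reactants: 15 2,4-bis(benzyloxy)-6-hydroxybenzaldehyde
Product: 16 2,4-bis(benzyloxy)-6-(methoxymethoxy)benzaldehyde
Conditions: MOMCl, iPr2NEt, CH2Cl2, 0 to 40 °C
Reagents that add atoms: chloromethyl methyl ether, COCCl
Why: O-alkylation of the chelated phenol by the reactive chloromethyl ether; the acetal withstands base, organometallics and the metathesis catalyst and is removable without touching benzyl ethers.

Step 12
Reactants: 16 2,4-bis(benzyloxy)-6-(methoxymethoxy)benzaldehyde
Product: 18 rac-1-[2,4-bis(benzyloxy)-6-(methoxymethoxy)phenyl]prop-2-yn-1-yl acetate, via bromomagnesium alkoxide 17 (not isolated)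
Conditions: HC≡CMgBr (1.3 equiv), THF, 0 °C; then Ac2O, DMAP (cat.), 0 °C to rt; filtration through Et3N-deactivated silica
Reagents that add atoms: ethynylmagnesium bromide, C#C[Mg]Br; acetic anhydride, CC(=O)OC(C)=O
Why: Grignard addition to the aldehyde and acylation of the alkoxide in the same flask, which avoids isolating the easily ionised alcohol; the racemate suffices because the stereocentre is erased in step 13.

Step 13
Reactants: 13 (2R,3R)-5,7-bis(benzyloxy)-2-[3,4,5-tris(benzyloxy)phenyl]chroman-3-yl 3,4-bis(benzyloxy)-5-[2,3,4-tris(benzyloxy)-6-(prop-1-ynyl)phenoxy]benzoate; 18 rac-1-[2,4-bis(benzyloxy)-6-(methoxymethoxy)phenyl]prop-2-yn-1-yl acetate (1.5 equiv)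
Product: 19 ester 13 carrying at C8 the (1R)-1-[2,4-bis(benzyloxy)-6-(methoxymethoxy)phenyl]prop-2-yn-1-yl group
Conditions: CuOTf·0.5C6H6 (10 mol %), 2,6-bis[(4S)-4-phenyl-4,5-dihydrooxazol-2-yl]pyridine or its antipode (12 mol %), iPr2NEt, CH2Cl2, −20 °C, Ar
Reagents that add atoms: none
Why: copper-catalysed asymmetric propargylic substitution of the Friedel–Crafts type; the copper acetylide of 18 loses acetate to a ligand-bound copper allenylidene on which both enantiomers of 18 converge, and C8 of 13, the arene position that reacts in 4→8 flavan couplings, attacks the γ-carbon on the face left open by the ligand (4R). The propynyl group of 13 cannot form an acetylide and stays out, and a non-nucleophilic solvent is used because 18 would solvolyse in an alcohol.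

Step 14
Reactants: 19 ester 13 carrying at C8 the (1R)-1-[2,4-bis(benzyloxy)-6-(methoxymethoxy)phenyl]prop-2-yn-1-yl group
Product: 21 diyne, ester 13 carrying at C8 the (1R)-1-[2,4-bis(benzyloxy)-6-(methoxymethoxy)phenyl]but-2-yn-1-yl group, via lithium acetylide 20 (not isolated)
Conditions: LiN(SiMe3)2 (1.1 equiv), THF, −78 °C; MeOTf, −78 to −30 °C
Reagents that add atoms: methyl trifluoromethanesulfonate, COS(=O)(=O)C(F)(F)F
Why: as in step 6; the amide is basic enough for the sp C–H but not for the diarylpropargylic C4–H, so 4R should be retained, and the ester survives at −78 °C.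

Step 15
Reactants: 21 diyne, ester 13 carrying at C8 the (1R)-1-[2,4-bis(benzyloxy)-6-(methoxymethoxy)phenyl]but-2-yn-1-yl group
Product: 22 16-membered cycloalkyne in which C2≡C3 joins C1' of ring B to the (4R)-configured C4
Conditions: Mo(CAr)(OSiPh3)3 (Ar = 4-MeOC6H4, 15 mol %), powdered 5 Å molecular sieves, toluene, 80 °C, slow addition of 21 to a final 1 mM
Reagents that add atoms: none
Why: Ring-closing alkyne metathesis: the alkylidyne adds to one propynyl group by [2+2] cycloaddition to a molybdacyclobutadiene, cycloreversion loads the substrate on molybdenum, and the same sequence with the second propynyl group releases the cycloalkyne and a Mo≡CMe species that carries the chain. The closest known reaction type is the closure of 14- to 18-membered cycloalkynes from methyl-capped diynes with molybdenum alkylidyne triarylsilanolate catalysts. The only ring formed is the 16-membered one, closed as a macrocyclisation in which both alkyne carbons (C2 and C3) become ring members. From standard bond lengths the collinear unit C1'–C2≡C3–C4 spans about 4.1 Å against about 3.9 Å for the antiperiplanar C1'–C2–C3–C4 unit of the target, in which ring B is equatorial, so the ring should accept the triple bond without much strain. No stereocentre is formed, and the 4R centre is not at risk because neither acid nor base is present. The selectivity needed is ring closure over oligomerisation: high dilution with slow addition, trapping of 2-butyne by the sieves and the reversibility of chain-forming metathesis should direct the material to the ring. The substrate helps through three turn elements (the ortho-disposed ether and alkyne on ring B, the meta-disposed ring D and the cis-2,3 lower pyran), and it offers the catalyst nothing but two methyl-capped alkynes next to esters, ethers and an acetal that the catalyst leaves alone.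

Step 16
Reactants: 22 16-membered cycloalkyne
Product: 23 phenol, 22 with the methoxymethyl group on the ring-A oxygen removed
Conditions: HCl (0.5 M in MeOH)/THF, rt
Reagents that add atoms: none
Why: acid-catalysed acetal exchange of the aryl methoxymethyl ether; benzyl ethers and esters are stable, and room temperature is kept so that the doubly benzylic C4 is not ionised.

Step 17
Reactants: 23 phenol
Product: 24 (4R)-4H-chromene, O1 bonded to C2 with a C2=C3 double bond, inside the macrocycle
Conditions: AuCl(PPh3) (5 mol %), AgOTf (5 mol %), CH2Cl2, rt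
Reagents that add atoms: none
Why: gold-catalysed 6-endo-dig hydroalkoxylation, as known for ortho-(1,3-diarylpropargyl)phenols giving 2,4-diaryl-4H-chromenes; the gold-bound alkyne carries positive charge at C2, where the para and ortho oxygens of ring B stabilise it, so the phenol should add there and not at C3.

Step 18
Reactants: 24 (4R)-4H-chromene
Product: 26 (3R,4R)-2-methoxy-flavan-3-ol (C2 not defined), via 2,3-epoxide 25 (not isolated)
Conditions: DMDO (1.1 equiv, acetone solution), CH2Cl2/MeOH, −40 to 0 °C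
Reagents that add atoms: dimethyldioxirane, CC1(C)OO1; methanol, CO
Why: epoxidation of the electron-rich enol ether on the face opposite the pseudoaxial lower flavan on C4, then methanolysis of the epoxide at the benzylic acetal carbon C2, as with glycal epoxides; this sets 3R with O3 trans to the C4 substituent, and the C2 configuration is irrelevant because it is erased in step 20.

Step 19
Reactants: 26 (3R,4R)-2-methoxy-flavan-3-ol; 27 3,4,5-tris(benzyloxy)benzoic acid
Product: 28 3-O-[3,4,5-tris(benzyloxy)benzoyl] ester of 26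
Conditions: 27, (COCl)2, DMF (cat.), CH2Cl2, rt, evaporation; then 26, Et3N, DMAP, CH2Cl2, rt to 40 °C
Reagents that add atoms: none
Why: acylation of the hindered secondary alcohol by the acid chloride under nucleophilic catalysis; the ketal and the esters are stable to amine base.

Step 20
Reactants: 28 3-O-[3,4,5-tris(benzyloxy)benzoyl] ester of 26
Product: 30 pentadeca-O-benzyl ether of the target, upper unit (2R,3R,4R), lower unit (2R,3R), via acyloxonium ion 29 (not isolated)
Conditions: Et3SiH (5 equiv), BF3·OEt2 (2 equiv), CH2Cl2, −78 to −40 °C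
Reagents that add atoms: none
Why: Lewis-acid ionisation of the aryl ketal and silane reduction, the reaction type used for aryl C-glycosides; the 3-O-acyl carbonyl bridges C2 on the face of O3, so hydride should enter from the opposite face and place H2 trans to O3 and ring B cis to it (2R). The same face gives the product with ring B equatorial.

Step 21
Reactants: 30 pentadeca-O-benzyl ether of the target
Product: 31 target compound CNP0601265.1
Conditions: H2 (1 atm), Pd(OH)2/C, THF/MeOH, rt; filtration and concentration under Ar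
Reagents that add atoms: none
Why: hydrogenolysis of the fifteen benzyl ethers under neutral conditions, which leaves the esters, the diaryl ether, the flavan C–O bonds and all five stereocentres untouched.

## Compound list

1 | methyl gallate (methyl 3,4,5-trihydroxybenzoate) | COC(=O)c1cc(O)c(O)c(O)c1 | starting material
2 | methyl 3,4-bis(benzyloxy)-5-hydroxybenzoate | COC(=O)c1cc(O)c(OCc9ccccc9)c(OCc9ccccc9)c1 | intermediate
3 | 3,4,5-trihydroxybenzaldehyde | O=Cc1cc(O)c(O)c(O)c1 | starting material
4 | 3,4,5-tris(benzyloxy)benzaldehyde | O=Cc1cc(OCc9ccccc9)c(OCc9ccccc9)c(OCc9ccccc9)c1 | intermediate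
5 | 2-bromo-3,4,5-tris(benzyloxy)benzaldehyde | O=Cc1cc(OCc9ccccc9)c(OCc9ccccc9)c(OCc9ccccc9)c1Br | intermediate
6 | methyl 3,4-bis(benzyloxy)-5-[2,3,4-tris(benzyloxy)-6-formylphenoxy]benzoate | COC(=O)c1cc(Oc2c(C=O)cc(OCc9ccccc9)c(OCc9ccccc9)c2OCc9ccccc9)c(OCc9ccccc9)c(OCc9ccccc9)c1 | intermediate
7 | methyl 3,4-bis(benzyloxy)-5-[2,3,4-tris(benzyloxy)-6-ethynylphenoxy]benzoate | COC(=O)c1cc(Oc2c(C#C)cc(OCc9ccccc9)c(OCc9ccccc9)c2OCc9ccccc9)c(OCc9ccccc9)c(OCc9ccccc9)c1 | intermediate
8 | lithium acetylide of 7 | COC(=O)c1cc(Oc2c(C#C[Li])cc(OCc9ccccc9)c(OCc9ccccc9)c2OCc9ccccc9)c(OCc9ccccc9)c(OCc9ccccc9)c1 | intermediate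
9 | methyl 3,4-bis(benzyloxy)-5-[2,3,4-tris(benzyloxy)-6-(prop-1-ynyl)phenoxy]benzoate | COC(=O)c1cc(Oc2c(C#CC)cc(OCc9ccccc9)c(OCc9ccccc9)c2OCc9ccccc9)c(OCc9ccccc9)c(OCc9ccccc9)c1 | intermediate
10 | 3,4-bis(benzyloxy)-5-[2,3,4-tris(benzyloxy)-6-(prop-1-ynyl)phenoxy]benzoic acid | OC(=O)c1cc(Oc2c(C#CC)cc(OCc9ccccc9)c(OCc9ccccc9)c2OCc9ccccc9)c(OCc9ccccc9)c(OCc9ccccc9)c1 | intermediate
11 | (−)-epigallocatechin, (2R,3R)-2-(3,4,5-trihydroxyphenyl)chroman-3,5,7-triol | O[C@@H]1Cc2c(O)cc(O)cc2O[C@@H]1c1cc(O)c(O)c(O)c1 | starting material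
12 | (2R,3R)-5,7-bis(benzyloxy)-2-[3,4,5-tris(benzyloxy)phenyl]chroman-3-ol | O[C@@H]1Cc2c(OCc9ccccc9)cc(OCc9ccccc9)cc2O[C@@H]1c1cc(OCc9ccccc9)c(OCc9ccccc9)c(OCc9ccccc9)c1 | intermediate
13 | (2R,3R)-5,7-bis(benzyloxy)-2-[3,4,5-tris(benzyloxy)phenyl]chroman-3-yl 3,4-bis(benzyloxy)-5-[2,3,4-tris(benzyloxy)-6-(prop-1-ynyl)phenoxy]benzoate | O=C(O[C@@H]1Cc2c(OCc9ccccc9)cc(OCc9ccccc9)cc2O[C@@H]1c1cc(OCc9ccccc9)c(OCc9ccccc9)c(OCc9ccccc9)c1)c1cc(Oc2c(C#CC)cc(OCc9ccccc9)c(OCc9ccccc9)c2OCc9ccccc9)c(OCc9ccccc9)c(OCc9ccccc9)c1 | intermediate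
14 | 2,4,6-trihydroxybenzaldehyde | O=Cc1c(O)cc(O)cc1O | starting material
15 | 2,4-bis(benzyloxy)-6-hydroxybenzaldehyde | O=Cc1c(O)cc(OCc9ccccc9)cc1OCc9ccccc9 | intermediate
16 | 2,4-bis(benzyloxy)-6-(methoxymethoxy)benzaldehyde | COCOc1cc(OCc9ccccc9)cc(OCc9ccccc9)c1C=O | intermediate
17 | bromomagnesium 1-[2,4-bis(benzyloxy)-6-(methoxymethoxy)phenyl]prop-2-yn-1-olate (racemic) | C#CC(O[Mg]Br)c1c(OCOC)cc(OCc9ccccc9)cc1OCc9ccccc9 | intermediate
18 | rac-1-[2,4-bis(benzyloxy)-6-(methoxymethoxy)phenyl]prop-2-yn-1-yl acetate | C#CC(OC(C)=O)c1c(OCOC)cc(OCc9ccccc9)cc1OCc9ccccc9 | intermediate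
19 | ester 13 carrying at C8 the (1R)-1-[2,4-bis(benzyloxy)-6-(methoxymethoxy)phenyl]prop-2-yn-1-yl group (4R; lower 2R,3R) | C#C[C@@H](c2c3O[C@H](c4cc(OCc9ccccc9)c(OCc9ccccc9)c(OCc9ccccc9)c4)[C@H](OC(=O)c5cc(Oc6c(C#CC)cc(OCc9ccccc9)c(OCc9ccccc9)c6OCc9ccccc9)c(OCc9ccccc9)c(OCc9ccccc9)c5)Cc3c(OCc9ccccc9)cc2OCc9ccccc9)c3c(OCc9ccccc9)cc(OCc9ccccc9)cc3OCOC | intermediate
20 | lithium acetylide of 19 | [Li]C#C[C@@H](c2c3O[C@H](c4cc(OCc9ccccc9)c(OCc9ccccc9)c(OCc9ccccc9)c4)[C@H](OC(=O)c5cc(Oc6c(C#CC)cc(OCc9ccccc9)c(OCc9ccccc9)c6OCc9ccccc9)c(OCc9ccccc9)c(OCc9ccccc9)c5)Cc3c(OCc9ccccc9)cc2OCc9ccccc9)c3c(OCc9ccccc9)cc(OCc9ccccc9)cc3OCOC | intermediate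
21 | diyne, ester 13 carrying at C8 the (1R)-1-[2,4-bis(benzyloxy)-6-(methoxymethoxy)phenyl]but-2-yn-1-yl group (4R; lower 2R,3R) | CC#C[C@@H](c2c3O[C@H](c4cc(OCc9ccccc9)c(OCc9ccccc9)c(OCc9ccccc9)c4)[C@H](OC(=O)c5cc(Oc6c(C#CC)cc(OCc9ccccc9)c(OCc9ccccc9)c6OCc9ccccc9)c(OCc9ccccc9)c(OCc9ccccc9)c5)Cc3c(OCc9ccccc9)cc2OCc9ccccc9)c3c(OCc9ccccc9)cc(OCc9ccccc9)cc3OCOC | intermediate
22 | 16-membered cycloalkyne, C2≡C3 between C1' of ring B and (4R)-C4, ring-A oxygen as methoxymethyl ether | C1#C[C@@H](c2c3O[C@H](c4cc(OCc9ccccc9)c(OCc9ccccc9)c(OCc9ccccc9)c4)[C@H](OC(=O)c5cc(Oc6c1cc(OCc9ccccc9)c(OCc9ccccc9)c6OCc9ccccc9)c(OCc9ccccc9)c(OCc9ccccc9)c5)Cc3c(OCc9ccccc9)cc2OCc9ccccc9)c3c(OCc9ccccc9)cc(OCc9ccccc9)cc3OCOC | intermediate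
23 | phenol, 22 with the ring-A oxygen free | C1#C[C@@H](c2c3O[C@H](c4cc(OCc9ccccc9)c(OCc9ccccc9)c(OCc9ccccc9)c4)[C@H](OC(=O)c5cc(Oc6c1cc(OCc9ccccc9)c(OCc9ccccc9)c6OCc9ccccc9)c(OCc9ccccc9)c(OCc9ccccc9)c5)Cc3c(OCc9ccccc9)cc2OCc9ccccc9)c3c(OCc9ccccc9)cc(OCc9ccccc9)cc3O | intermediate
24 | (4R)-4H-chromene (flav-2-ene) inside the macrocycle | C1(=C[C@@H]2c3c(OCc9ccccc9)cc(OCc9ccccc9)cc3O1)c1cc(OCc9ccccc9)c(OCc9ccccc9)c(OCc9ccccc9)c1Oc1cc(cc(OCc9ccccc9)c1OCc9ccccc9)C(=O)O[C@@H]1Cc3c(OCc9ccccc9)cc(OCc9ccccc9)c2c3O[C@@H]1c1cc(OCc9ccccc9)c(OCc9ccccc9)c(OCc9ccccc9)c1 | intermediate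
25 | 2,3-epoxide of 24, oxygen on the face opposite the C4 substituent | O1[C@@H]2[C@@H]3c4c(OCc9ccccc9)cc(OCc9ccccc9)cc4O[C@]12c1cc(OCc9ccccc9)c(OCc9ccccc9)c(OCc9ccccc9)c1Oc1cc(cc(OCc9ccccc9)c1OCc9ccccc9)C(=O)O[C@@H]1Cc4c(OCc9ccccc9)cc(OCc9ccccc9)c3c4O[C@@H]1c1cc(OCc9ccccc9)c(OCc9ccccc9)c(OCc9ccccc9)c1 | intermediate
26 | (3R,4R)-2-methoxy-flavan-3-ol inside the macrocycle, C2 not defined | O[C@@H]1[C@@H]2c3c(OCc9ccccc9)cc(OCc9ccccc9)cc3OC1(OC)c1cc(OCc9ccccc9)c(OCc9ccccc9)c(OCc9ccccc9)c1Oc1cc(cc(OCc9ccccc9)c1OCc9ccccc9)C(=O)O[C@@H]1Cc3c(OCc9ccccc9)cc(OCc9ccccc9)c2c3O[C@@H]1c1cc(OCc9ccccc9)c(OCc9ccccc9)c(OCc9ccccc9)c1 | intermediate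
27 | 3,4,5-tris(benzyloxy)benzoic acid | OC(=O)c1cc(OCc9ccccc9)c(OCc9ccccc9)c(OCc9ccccc9)c1 | starting material
28 | 3-O-[3,4,5-tris(benzyloxy)benzoyl] ester of 26 | O=C(O[C@@H]1[C@@H]2c3c(OCc9ccccc9)cc(OCc9ccccc9)cc3OC1(OC)c1cc(OCc9ccccc9)c(OCc9ccccc9)c(OCc9ccccc9)c1Oc1cc(cc(OCc9ccccc9)c1OCc9ccccc9)C(=O)O[C@@H]1Cc3c(OCc9ccccc9)cc(OCc9ccccc9)c2c3O[C@@H]1c1cc(OCc9ccccc9)c(OCc9ccccc9)c(OCc9ccccc9)c1)c1cc(OCc9ccccc9)c(OCc9ccccc9)c(OCc9ccccc9)c1 | intermediate
29 | acyloxonium (2-aryl-1,3-dioxolan-2-ylium) ion bridging C2 and O3 on the face of O3, methoxytrifluoroborate salt | [C+]1(c5cc(OCc9ccccc9)c(OCc9ccccc9)c(OCc9ccccc9)c5)O[C@@H]2[C@@H]3c4c(OCc9ccccc9)cc(OCc9ccccc9)cc4O[C@@]2(O1)c1cc(OCc9ccccc9)c(OCc9ccccc9)c(OCc9ccccc9)c1Oc1cc(cc(OCc9ccccc9)c1OCc9ccccc9)C(=O)O[C@@H]1Cc4c(OCc9ccccc9)cc(OCc9ccccc9)c3c4O[C@@H]1c1cc(OCc9ccccc9)c(OCc9ccccc9)c(OCc9ccccc9)c1.CO[B-](F)(F)F | intermediate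
30 | pentadeca-O-benzyl ether of the target, upper (2R,3R,4R), lower (2R,3R) | O=C(O[C@@H]1[C@@H]2c3c(OCc9ccccc9)cc(OCc9ccccc9)cc3O[C@@H]1c1cc(OCc9ccccc9)c(OCc9ccccc9)c(OCc9ccccc9)c1Oc1cc(cc(OCc9ccccc9)c1OCc9ccccc9)C(=O)O[C@@H]1Cc3c(OCc9ccccc9)cc(OCc9ccccc9)c2c3O[C@@H]1c1cc(OCc9ccccc9)c(OCc9ccccc9)c(OCc9ccccc9)c1)c1cc(OCc9ccccc9)c(OCc9ccccc9)c(OCc9ccccc9)c1 | intermediate
31 | CNP0601265.1 | O=C(O[C@@H]1[C@@H]2c3c(O)cc(O)cc3O[C@@H]1c1cc(O)c(O)c(O)c1Oc1cc(cc(O)c1O)C(=O)O[C@@H]1Cc3c(O)cc(O)c2c3O[C@@H]1c1cc(O)c(O)c(O)c1)c1cc(O)c(O)c(O)c1 | target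

## Step count and least certain steps

Total: 21 steps. Longest linear sequence: 16 steps (steps 2 to 7, 9 and 13 to 21, from 3).

Step 15 (key step). The most likely failure is intermolecular metathesis to oligomers, or no turnover because the alkyne on C4 is shielded by two ortho-disubstituted aryl groups. The fallback closes the ring at the lower ester instead and forms the triple bond by acetylide addition:
- Acetylide 8 is added to aldehyde 16 (THF, −78 °C) to give the racemic 1,3-diarylpropargylic alcohol F1.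
- F1 is ionised with Sc(OTf)3 (cat., CH2Cl2, −40 °C) in the presence of 12, whose C8 attacks in a Friedel–Crafts propargylation. This gives the (4R)-seco hydroxy ester F2 together with its C4 epimer F3, which is removed by chromatography.
- F2 is saponified (LiOH) to the seco acid F4.
- Yamaguchi macrolactonisation (2,4,6-trichlorobenzoyl chloride, Et3N, then DMAP, toluene, high dilution) of F4 returns to the route at 22.
The price is that C4 is set by separation and not by a catalyst.

Step 13. The most likely failures are loss of catalyst control through uncatalysed ionisation of the very electron-rich acetate, attack of C6 in place of C8, or slow attack of a non-phenolic arene on the stabilised copper allenylidene. The fallback does not use the terminal alkyne at all. Aldehyde 16 is treated with 1-propynylmagnesium bromide to give racemic 1-[2,4-bis(benzyloxy)-6-(methoxymethoxy)phenyl]but-2-yn-1-ol F5. F5 is coupled with 13 under Sc(OTf)3 catalysis (CH2Cl2, −40 °C) in a Friedel–Crafts propargylation, and the (4S)-epimer F6 is separated by chromatography. The route is rejoined at 21, and steps 12 and 14 are not needed.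

Step 17. The most likely failure is attack of the phenol at C3 (5-exo closure to a benzylidene dihydrobenzofuran) if ring geometry overrides the electronic bias. The fallback forms the C2–O bond through a carbonyl group:
- 22 is hydrated (AuCl(PPh3), AgOTf, dioxane/H2O, 60 °C), with water adding at the benzylic carbon, to give the macrocyclic aryl ketone F7.
- HCl in MeOH removes the methoxymethyl group, and the phenol closes on the ketone to give the 2-methoxy-flavan F8.
- Pyridinium p-toluenesulfonate in toluene at 80 °C eliminates methanol from F8 and returns to the route at 24.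

Step 20. The most likely failures are hydride delivery to the wrong face of the C2 cation, because the required face is also that of the pseudoaxial C4 substituent, or reduction at the acyloxonium carbon. The fallback sets C2 by displacement and not by reduction of a cation:
- The ketal 26 is hydrolysed (pyridinium p-toluenesulfonate, acetone/H2O) to the ring-opened α-hydroxy ketone F9.
- Chelation-controlled reduction with Zn(BH4)2 (Et2O/THF, −20 °C) gives the anti-diol F10, (2S,3R).
- Mitsunobu cyclisation (PPh3, DIAD, THF) of the phenol onto the benzylic C2 with inversion gives the 2,3-cis flavan-3-ol F11.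
- F11 is acylated with the acid chloride of 27 as in step 19 and returns to the route at 30.

## Further compounds

F1 | step 15 | methyl 3,4-bis(benzyloxy)-5-[2,3,4-tris(benzyloxy)-6-{3-[2,4-bis(benzyloxy)-6-(methoxymethoxy)phenyl]-3-hydroxyprop-1-ynyl}phenoxy]benzoate (racemic) | COC(=O)c1cc(Oc2c(C#CC(O)c3c(OCOC)cc(OCc9ccccc9)cc3OCc9ccccc9)cc(OCc9ccccc9)c(OCc9ccccc9)c2OCc9ccccc9)c(OCc9ccccc9)c(OCc9ccccc9)c1
F2 | step 15 | (4R)-seco hydroxy ester, C4 bonded to C8 of 12, ring-D methyl ester, lower 3-OH free | COC(=O)c5cc(Oc6c(C#C[C@@H](c2c3O[C@H](c4cc(OCc9ccccc9)c(OCc9ccccc9)c(OCc9ccccc9)c4)[C@H](O)Cc3c(OCc9ccccc9)cc2OCc9ccccc9)c3c(OCc9ccccc9)cc(OCc9ccccc9)cc3OCOC)cc(OCc9ccccc9)c(OCc9ccccc9)c6OCc9ccccc9)c(OCc9ccccc9)c(OCc9ccccc9)c5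
F3 | step 15 | (4S)-epimer of F2 | COC(=O)c5cc(Oc6c(C#C[C@H](c2c3O[C@H](c4cc(OCc9ccccc9)c(OCc9ccccc9)c(OCc9ccccc9)c4)[C@H](O)Cc3c(OCc9ccccc9)cc2OCc9ccccc9)c3c(OCc9ccccc9)cc(OCc9ccccc9)cc3OCOC)cc(OCc9ccccc9)c(OCc9ccccc9)c6OCc9ccccc9)c(OCc9ccccc9)c(OCc9ccccc9)c5
F4 | step 15 | (4R)-seco hydroxy acid from F2 | OC(=O)c5cc(Oc6c(C#C[C@@H](c2c3O[C@H](c4cc(OCc9ccccc9)c(OCc9ccccc9)c(OCc9ccccc9)c4)[C@H](O)Cc3c(OCc9ccccc9)cc2OCc9ccccc9)c3c(OCc9ccccc9)cc(OCc9ccccc9)cc3OCOC)cc(OCc9ccccc9)c(OCc9ccccc9)c6OCc9ccccc9)c(OCc9ccccc9)c(OCc9ccccc9)c5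
F5 | step 13 | rac-1-[2,4-bis(benzyloxy)-6-(methoxymethoxy)phenyl]but-2-yn-1-ol | CC#CC(O)c1c(OCOC)cc(OCc9ccccc9)cc1OCc9ccccc9
F6 | step 13 | (4S)-epimer of 21 | CC#C[C@H](c2c3O[C@H](c4cc(OCc9ccccc9)c(OCc9ccccc9)c(OCc9ccccc9)c4)[C@H](OC(=O)c5cc(Oc6c(C#CC)cc(OCc9ccccc9)c(OCc9ccccc9)c6OCc9ccccc9)c(OCc9ccccc9)c(OCc9ccccc9)c5)Cc3c(OCc9ccccc9)cc2OCc9ccccc9)c3c(OCc9ccccc9)cc(OCc9ccccc9)cc3OCOC
F7 | step 17 | macrocyclic aryl ketone, C2 carbonyl and C3 methylene, (4R), methoxymethyl ether retained | O=C1C[C@@H](c2c3O[C@H](c4cc(OCc9ccccc9)c(OCc9ccccc9)c(OCc9ccccc9)c4)[C@H](OC(=O)c5cc(Oc6c1cc(OCc9ccccc9)c(OCc9ccccc9)c6OCc9ccccc9)c(OCc9ccccc9)c(OCc9ccccc9)c5)Cc3c(OCc9ccccc9)cc2OCc9ccccc9)c3c(OCc9ccccc9)cc(OCc9ccccc9)cc3OCOC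
F8 | step 17 | (4R)-2-methoxy-flavan inside the macrocycle, C3 methylene, C2 not defined | C1[C@@H]2c3c(OCc9ccccc9)cc(OCc9ccccc9)cc3OC1(OC)c1cc(OCc9ccccc9)c(OCc9ccccc9)c(OCc9ccccc9)c1Oc1cc(cc(OCc9ccccc9)c1OCc9ccccc9)C(=O)O[C@@H]1Cc3c(OCc9ccccc9)cc(OCc9ccccc9)c2c3O[C@@H]1c1cc(OCc9ccccc9)c(OCc9ccccc9)c(OCc9ccccc9)c1
F9 | step 20 | ring-opened α-hydroxy ketone, C2 carbonyl, (3R,4R), ring-A phenol free | O[C@H]([C@@H]2c3c(OCc9ccccc9)cc(OCc9ccccc9)cc3O)C(=O)c1cc(OCc9ccccc9)c(OCc9ccccc9)c(OCc9ccccc9)c1Oc1cc(cc(OCc9ccccc9)c1OCc9ccccc9)C(=O)O[C@@H]1Cc3c(OCc9ccccc9)cc(OCc9ccccc9)c2c3O[C@@H]1c1cc(OCc9ccccc9)c(OCc9ccccc9)c(OCc9ccccc9)c1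
F10 | step 20 | anti-diol, (2S,3R,4R), ring-A phenol free | O[C@H]([C@@H]2c3c(OCc9ccccc9)cc(OCc9ccccc9)cc3O)[C@@H](O)c1cc(OCc9ccccc9)c(OCc9ccccc9)c(OCc9ccccc9)c1Oc1cc(cc(OCc9ccccc9)c1OCc9ccccc9)C(=O)O[C@@H]1Cc3c(OCc9ccccc9)cc(OCc9ccccc9)c2c3O[C@@H]1c1cc(OCc9ccccc9)c(OCc9ccccc9)c(OCc9ccccc9)c1
F11 | step 20 | dodeca-O-benzyl (2R,3R,4R)-flavan-3-ol inside the macrocycle, upper 3-OH free | O[C@@H]1[C@@H]2c3c(OCc9ccccc9)cc(OCc9ccccc9)cc3O[C@@H]1c1cc(OCc9ccccc9)c(OCc9ccccc9)c(OCc9ccccc9)c1Oc1cc(cc(OCc9ccccc9)c1OCc9ccccc9)C(=O)O[C@@H]1Cc3c(OCc9ccccc9)cc(OCc9ccccc9)c2c3O[C@@H]1c1cc(OCc9ccccc9)c(OCc9ccccc9)c(OCc9ccccc9)c1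
A1 | alternative 1 | open-chain precursor with C4 methyl ether, 3-O-galloyl ester and C2 3,5-bis(benzyloxy)phenyl ether | O=C(O[C@H](C(OC)c2c3O[C@H](c4cc(OCc9ccccc9)c(OCc9ccccc9)c(OCc9ccccc9)c4)[C@H](O[Si](C)(C)C(C)(C)C)Cc3c(OCc9ccccc9)cc2OCc9ccccc9)[C@H](Oc3cc(OCc9ccccc9)cc(OCc9ccccc9)c3)c1cc(OCc9ccccc9)c(OCc9ccccc9)c(OCc9ccccc9)c1Oc1cc(cc(OCc9ccccc9)c1OCc9ccccc9)C(=O)OCC[Si](C)(C)C)c1cc(OCc9ccccc9)c(OCc9ccccc9)c(OCc9ccccc9)c1
A2 | alternative 1 | C4–C8 linked bisflavan with silyl ether on lower O3 and silylethyl ester on ring D | O=C(O[C@@H]1[C@@H](c2c3O[C@H](c4cc(OCc9ccccc9)c(OCc9ccccc9)c(OCc9ccccc9)c4)[C@H](O[Si](C)(C)C(C)(C)C)Cc3c(OCc9ccccc9)cc2OCc9ccccc9)c3c(OCc9ccccc9)cc(OCc9ccccc9)cc3O[C@@H]1c1cc(OCc9ccccc9)c(OCc9ccccc9)c(OCc9ccccc9)c1Oc1cc(cc(OCc9ccccc9)c1OCc9ccccc9)C(=O)OCC[Si](C)(C)C)c1cc(OCc9ccccc9)c(OCc9ccccc9)c(OCc9ccccc9)c1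
A3 | alternative 2 | upper unit with ortho-hydroxybenzyl alcohol on C4 and (Z)-2-arylvinyl ester on ring D | O=C(O[C@@H]1[C@@H](c2c(O)c(CO)c(OCc9ccccc9)cc2OCc9ccccc9)c3c(OCc9ccccc9)cc(OCc9ccccc9)cc3O[C@@H]1c1cc(OCc9ccccc9)c(OCc9ccccc9)c(OCc9ccccc9)c1Oc1cc(cc(OCc9ccccc9)c1OCc9ccccc9)C(=O)O/C=C\c1cc(OCc9ccccc9)c(OCc9ccccc9)c(OCc9ccccc9)c1)c1cc(OCc9ccccc9)c(OCc9ccccc9)c(OCc9ccccc9)c1
A4 | alternative 2 | pentadeca-O-benzyl ether of the target (identical with 30) | O=C(O[C@@H]1[C@@H]2c3c(OCc9ccccc9)cc(OCc9ccccc9)cc3O[C@@H]1c1cc(OCc9ccccc9)c(OCc9ccccc9)c(OCc9ccccc9)c1Oc1cc(cc(OCc9ccccc9)c1OCc9ccccc9)C(=O)O[C@@H]1Cc3c(OCc9ccccc9)cc(OCc9ccccc9)c2c3O[C@@H]1c1cc(OCc9ccccc9)c(OCc9ccccc9)c(OCc9ccccc9)c1)c1cc(OCc9ccccc9)c(OCc9ccccc9)c(OCc9ccccc9)c1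
A5 | alternative 3 | benzylated 4→8 dimer with ring B as brominated ortho-quinone monoketal and one free phenol on ring D | O=C(O[C@@H]1[C@@H](c2c3O[C@H](c4cc(OCc9ccccc9)c(OCc9ccccc9)c(OCc9ccccc9)c4)[C@H](OC(=O)c5cc(O)c(OCc9ccccc9)c(OCc9ccccc9)c5)Cc3c(OCc9ccccc9)cc2OCc9ccccc9)c3c(OCc9ccccc9)cc(OCc9ccccc9)cc3O[C@@H]1C1=CC(OC)(OC)C(=O)C(OCc9ccccc9)=C1Br)c1cc(OCc9ccccc9)c(OCc9ccccc9)c(OCc9ccccc9)c1
A6 | alternative 3 | macrocyclic 2'-aryloxy dienone | O=C(O[C@@H]1[C@@H]2c3c(OCc9ccccc9)cc(OCc9ccccc9)cc3O[C@@H]1C1=CC(OC)(OC)C(=O)C(OCc9ccccc9)=C1Oc1cc(cc(OCc9ccccc9)c1OCc9ccccc9)C(=O)O[C@@H]1Cc3c(OCc9ccccc9)cc(OCc9ccccc9)c2c3O[C@@H]1c1cc(OCc9ccccc9)c(OCc9ccccc9)c(OCc9ccccc9)c1)c1cc(OCc9ccccc9)c(OCc9ccccc9)c(OCc9ccccc9)c1
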